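All runs are simulated from invented constants; noise was put on by code.

What I want is the share of the dosed free monomer that has reacted at 4.0 min, and the chain length then.

- Tuesday's: free monomer 0.10 M (fed, over 4.0 min); protic impurity 0.10 M; initiator 0.60 mM; the very flask that is asked about, followed so far; the fed solution adds 0.50 times the starting volume
- flask: free monomer 0.10 M (fed, over 4.0 min); protic impurity 0.100 M; initiator 0.60 mM; time 4.0 min; the fed solution adds 0.50 times the starting volume

Tuesday's run (percent of the free monomer charged)

| time / s | monomer in chains / % | free monomer / % |
|---|---|---|
| 12.0 | 1.6 | 6.0 |
| 25.0 | 0.7 | 9.9 |
| 40.0 | 0.3 | 15.2 |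
| 50.0 | 2.7 | 19.6 |
| 60.0 | 0.9 | 21.4 |
| 80.0 | 2.4 | 28.6 |

(scatter of a reading: 1 percentage point)

- average number of monomer units in a chain (living and dead chains, two that joined counted as one) at 4.0 min
- part of the free monomer that has reacted at 4.0 min

- charges are per starting volume, the dose included; the dosed solution carries all of it
- the average divides the monomer in chains by the number of chains, living and dead together; two radicals that join make one chain
- the earlier runs do not show the number of chains; that part of a forecast is a guess
- percentages count the whole charge, also what has not yet gone in

1. Two times matter: the dosing time 4.0 min, and the time the flask takes to consume free monomer. I call the second the consumption time.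

2. Tuesday's run is this same flask. At 80.0 s, 33.3% of the charge has gone in and 28.6% stands free, so the shortfall is 4.73%, with 1 percentage point of scatter.

3. I assume pseudo-first-order loss. The shortfall is then the squared time over twice the dosing time and the consumption time, which gives 4.69 min.

4. I also assume the active centres thin out as the volume grows, which stretches this 1.29-fold by the end of dosing, to 6.04 min.

5. The dose number, dosing time over consumption time, is 0.663. Feed and loss cross when the free share reaches 151%, more than the whole charge, so the feed stays ahead throughout the dose. Integrating gives 26.9% reacted. Tuesday's readings do not show the number of chains, so I reckon no dp.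

The forecast says 24% and dp 25, and of the latter: “The chain count is a guess”.

    initiator → 2 initiating radical (k = 0.00610 s⁻¹)
    free monomer + initiating radical → growing radical + monomer in chains (k = 3.90 × 10⁵ L mol⁻¹ s⁻¹)
    free monomer + growing radical → monomer in chains + growing radical, rate k3*[growing radical]*[free monomer] (k = 3400 L mol⁻¹ s⁻¹)
    2 growing radical → dead chain (k = 3.00 × 10⁶ L mol⁻¹ s⁻¹)
    protic impurity + free monomer → quenched substrate (k = 0.00490 L mol⁻¹ s⁻¹)

The flask gives 24.4% and dp 45.3. Its free monomer rises from 41.1% at 2.00 min to 75.6% at 4.00 min, still below the crossing at 151%. My reckoning stands 2.5 points higher.

The neighbour flask holds 0.060 M of free monomer. Neither time contains the charge, so the dose number stays 0.663 and again gives 26.9%. The computed result there is 24.9%.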